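The earlier runs and the new flask come from a simulation with made-up constants; the scatter is artificial.

The flask holds twice the substrate of the midnight run, with an equal charge of coupling partner, and it runs 4.50 times as long as that run's last reading.

all flasks: coupling partner 1.71 M
- midnight: substrate 0.90 M; run made earlier
- flask: substrate 1.8 M; time 6.0 min
midnight run (percent of the substrate charged)

| time / s | side product / % | target / % |
|---|---|---|
| 12.0 | 1.0 | 0.1 |
| 25.0 | 2.0 | 2.5 |
| 40.0 | 2.7 | 5.4 |
| 50.0 | 2.3 | 6.1 |
| 60.0 | 1.6 | 7.9 |
| 80.0 | 1.9 | 12.2 |

(readings scatter by 1 percentage point)
1. time up to 6.0 min at which side product stands highest
2. the amount of side product, in percent of the substrate charged, at that time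
3. the first time at which side product reaches 13%, in the same percent, in min
- in percentages every species weighs as the substrate in it: one side product counts as two
- what was read earlier has a scatter of 1 percentage point, one standard deviation
- steps under discussion: substrate + coupling partner + target -> 2 target; substrate + coupling partner -> target; substrate + target -> side product

The midnight target readings climb roughly in proportion to time, and my own reckoning takes the same for the flask as a working assumption, setting aside the listed step in which target makes more target. Side product forms from substrate and target, so under that assumption its share grows with the substrate charge and the square of time. Folding these together gives the square-law side share, the last midnight side share multiplied by the charge ratio and the squared time ratio: 76.9%. It rests on one reading of 1.9% with a scatter of 1 percentage point, so it is rough.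

The square law reaches 13% in the flask at 2.47 min. The test is the balance: the target share, extended in proportion to time, gives 54.9%, and together with 76.9% that makes 132%, more than the charge. I therefore use the one number for the early level and not for the end. No listed step consumes side product, so I place the highest value at the time limit.

The forecast gives 2.4 min, slightly earlier than mine, and 37% at 6 min: “Nothing destroys side product, so it peaks at the end”.

The flask gives 43.0% at 6.00 min and reaches the level at 2.26 min.

    substrate + coupling partner + target → 2 target (k = 0.00614 M⁻² s⁻¹)
    substrate + coupling partner → target (k = 6.71 × 10⁻⁴ M⁻¹ s⁻¹)
    substrate + target → side product (k = 0.00318 M⁻¹ s⁻¹)

The best lies 6 points above the forecast and stands at 55.9% of 76.9%, with 18.9% of the substrate left at that time. The neighbouring flask charged with 0.72 M of substrate has a square-law share of 30.8%, and its simulated best is 21.9%, which is 71.1% of that share.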